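The runs were generated by integration from invented constants; noise was put on by code.

**The question.** I want the share of isomer of the product A in that isomer plus target, early and late, in the flask charged with equal amounts of starting material and other conformer.

| flask | starting material | other conformer | remark | time |
|---|---|---|---|---|
| summer | 0.30 M | 0.20 M | run made earlier |  |
| autumn | 0.30 M | 0.45 M | run made earlier |  |
| noon | 0.45 M | 0.30 M | run made earlier |  |
| flask | 0.30 M | 0.300 M |  | 2.0 h |

| run | time / min | isomer of the product A / % | target / % |
|---|---|---|---|
| summer | 10.0 | 1.9 | 1.8 |
| summer | 25.0 | 3.2 | 1.8 |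
| summer | 50.0 | 6.0 | 3.4 |
| summer | 80.0 | 7.0 | 2.6 |
| autumn | 6.00 | 0.7 | 1.1 |
| autumn | 12.0 | 2.6 | 1.2 |
| autumn | 30.0 | 5.1 | 1.7 |
| autumn | 80.0 | 8.1 | 2.6 |
| noon | 20.0 | 4.0 | 1.4 |
| noon | 40.0 | 6.1 | 3.1 |
| noon | 50.0 | 6.0 | 1.8 |
| noon | 80.0 | 7.6 | 3.6 |

(each reading ± 0.5 percentage points)

- share of isomer of the product A in isomer of the product A plus target at 40 s
- share of isomer of the product A in isomer of the product A plus target at 2.0 h
- which of isomer of the product A and target there is more of at 2.0 h



**The start.** The first reading of the autumn run, at 6.00 min, shows 0.7% of isomer of the product A and 1.1% of target, so target reads 0.4 percentage points ahead against a scatter of 0.5 points, and the share reads 38.9%.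

**The crossing.** At 12.0 min that run's target reads 1.2%, nearly unchanged, which is a knee, while isomer of the product A reads 2.6%, more than target. So in the autumn run the crossing lies no later than this reading, and with the order at 6.00 min inside the scatter it may lie before that one too. Since the autumn share reads higher at 12.0 min than at 6.00 min, I put the flask at 40 s below 38.9%, and these are noisy readings.

**The level.** From 30.0 min on the share stops climbing, so I replace the curve by its mean over those 7 readings, which gives 70.9%. This is the level share, the summed isomer of the product A over the summed isomer and target. The readings at 80.0 min alone give 72.1% and the earlier ones 69.9%, so I take the mean's error as 2.2 points. At 2.0 h I commit to the level share, with isomer of the product A ahead.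

**The forecast.** It gives 45% early, 71% late and isomer of the product A in the lead, and says of the early value: “both amounts would be far below the noise”.

**The result.** The flask gives 27.0% at 40 s and 71.9% at 2.0 h, with 8.78% of isomer of the product A against 3.43% of target.

    starting material ⇌ other conformer (K = 1.40, k = 5.40 × 10⁻⁵ s⁻¹)
    starting material → target (k = 2.30 × 10⁻⁴ s⁻¹)
    other conformer → isomer of the product A (k = 6.90 × 10⁻⁵ s⁻¹)
    target ⇌ isomer of the product A (K = 0.970, k = 3.50 × 10⁻⁴ s⁻¹)
    target ⇌ isomer of the product B (K = 16.0, k = 0.00990 s⁻¹)

**The comparison.** The early share lies 18 points below the forecast, and in the flask isomer of the product A draws level with target at 0.0910 h, later than 40 s. The level share stands 1.00 point from the flask's late value, less than the drift. The neighbour flask with 0.18 M of other conformer gives 68.2%, which is 2.7 points under the level share.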